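## Structural features

The target is a single benzene ring with five substituents: a carboxyl group at C1, hydroxyls at C2 and C4, a methyl at C5 and a 13-methyltetradecyl chain at C6 (twelve methylenes ending in an isopropyl group). Only C3 carries hydrogen. There is no stereocentre and no second ring, so the problem is purely one of regiochemistry. The substituents from C4 round to C2 are contiguous, and the chain at C6 sits between two carbon substituents, which makes that side of the ring crowded. The fragile unit is the 2,4-dihydroxybenzoic acid: it loses CO2 readily in hot or strongly acidic media, and the free resorcinol is oxidisable under base, so the acid should not pass through ether cleavages. The iso-branched C15 chain is not a stock fragment and has to be assembled. The real difficulty is placing methyl and carboxyl on the two carbons that flank the chain without touching C3. The key step exploits the fact that C1 is ortho to the oxygen on C2 and para to the oxygen on C4, whereas C3 is only ortho to both. C5 has the same ortho/para relationship, and at the 5-alkylresorcinol stage C1 and C5 are equivalent by symmetry, so formyl (later methyl) enters one of them and CO2 then enters the only one left.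

## Logic of the disconnections

In 14 the bond between ring carbon C1 and the carboxyl carbon is cut, leading to 12. The cut is made there because C1 is the one free ring carbon activated ortho and para by oxygen, and because the acid is the most labile function and belongs at the very end. The gain is a precursor with no protecting groups and no decarboxylation risk upstream. The demand is that C-carboxylation prefers C1 over C3 and that the acid is released from chelate 13 without heating in acid.

In 12 the two O–H bonds are traced back to the O–CH3 bonds of 10. Free phenols would quench organomagnesium reagents and complicate electrophilic formylation, whereas methyl ethers pass through every earlier step unchanged. The gain is that all carbon–carbon bond formation can be done on a robust, neutral arene. The demand is complete cleavage of both ethers through 11, which is easy here because no other Lewis-acid-sensitive group is present.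

In 10 the C5 methyl is traced back to the formyl group of 8 (exchange of C–H bonds for C=O). A methyl cation equivalent would give poor regiocontrol and over-alkylation, while a formyl group deactivates the ring after a single substitution. The gain is access to a highly selective formylation. The demand is full deoxygenation through 9 without benzylation of a second arene.

In 8 the bond between the ring and the formyl carbon is cut, leading to 6. The carbon concerned is para to one methoxy group and ortho to the other, and in 6 the two carbons of this kind are identical by symmetry. The gain is a symmetrical 1,3,5-trisubstituted arene. The demand is that the electrophile chooses a carbon beside the chain and not the carbon between the two methoxy groups.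

In 6 the bond between the benzylic carbon and the second chain carbon is cut, leading to 4 and 5, the latter made from 3. A benzylic bromide and a primary alkylmagnesium reagent are a matched pair for copper-catalysed sp3–sp3 coupling. This direct coupling is two steps shorter than an olefination–hydrogenation detour. The gain is a stock aromatic piece and a C14 chain piece. The demand is that cross-coupling outruns homocoupling of the benzylic halide.

In 3 the bond between C11 and the isopropyl methine is cut, leading to 1 and 2. Both are commodity reagents and the branch is placed unambiguously at the chain terminus. The gain is a chain synthesis in one operation. The demand is monosubstitution of a symmetrical bifunctional electrophile.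

## Other disconnections considered

Alternative 1: The cut is the C1–C6 ring bond, with the whole arene unfolded into a masked polyketide chain. 14 would arise by hydrolytic opening of 7-hydroxy-2,2,6-trimethyl-5-(13-methyltetradecyl)-4H-1,3-benzodioxin-4-one (A1), and A1 from the diketo-dioxinone 2,2-dimethyl-6-(3,17-dimethyl-2,4-dioxooctadecyl)-4H-1,3-dioxin-4-one (A2).
- Forward key step: a mild amine or carbonate base would enolise A2, the dioxinone α-carbon would add to the chain-bearing ketone, and dehydration with enolisation would deliver A1.
- In favour: every substituent position is fixed by the constitution of A2, so no C1-versus-C3 question arises. The conditions are mild, and the carboxyl arrives masked and protected against decarboxylation.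
- Against: A2 is a sensitive tricarbonyl equivalent. It needs an acyl building block that already contains the whole branched chain plus one carbon, a C-acylation of a keto-dioxinone, and a methyl placed specifically on the carbon between the two ketones. The methyl-bearing diketone is also more hindered in the aldol closure, and an unmasking step follows A1.
- Comparison: on structure this alternative is the better one for certainty of the carboxyl position. On mechanism it replaces an electrophilic substitution on a finished ring by an aldol condensation and aromatisation. On step economy it should be no shorter than the six steps chosen, and probably longer once A2 is counted from stock materials.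

Alternative 2: The cuts are the C1–C2 and C2–C3 ring bonds. C2 would come from carbon monoxide (A5) and the other five ring carbons from the enyne acetate methyl 4-acetoxy-4-methyl-3-(13-methyltetradecyl)hex-2-en-5-ynoate (A4). The product would be methyl 4-acetoxy-2-hydroxy-5-methyl-6-(13-methyltetradecyl)benzoate (A3).
- Forward key step: with catalytic [RhCl(CO)2]2 under A5, the acetoxy group of A4 would shift to the neighbouring alkyne carbon, the resulting rhodium carbenoid/metallacycle would take up A5 and close onto the enoate carbon, and tautomerisation would give A3.
- In favour: the ring is built catalytically with a one-carbon gas as C2, every position is set by A4, and the two phenolic oxygens emerge differentiated.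
- Against: A4 combines a tertiary propargylic acetate prone to ionisation with a trisubstituted, electron-poor enoate carrying the long chain, and its preparation would take several steps. The electron-poor alkene terminus is a less favourable partner for the metallacycle. A3 then needs hydrolysis of an acetate and of a doubly ortho-substituted methyl ester, under conditions forcing enough to threaten decarboxylation.
- Comparison: on structure it is the equal or the better of the chosen plan in regiochemical definition. On mechanism it relies on a transition-metal carbonylative annulation where the chosen plan uses a main-group carboxylation. On step economy it is worse, and the differentiation of the two oxygens, its particular strength, is not needed for 14.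

Alternative 3: The cuts are the C5–C6 and C3–C4 ring bonds. Methyl 2,4-dimethoxy-5-methyl-6-(13-methyltetradecyl)benzoate (A6) would come from the pyrone methyl 4-methoxy-6-(13-methyltetradecyl)-2-oxo-2H-pyran-5-carboxylate (A7) and the ketene acetal 1,1-dimethoxyprop-1-ene (A8).
- Forward key step: on heating, the nucleophilic methyl-bearing carbon of A8 would bond to the chain-bearing C6 of A7 and the acetal carbon to C3 of A7. The bicyclic adduct would then extrude its lactone bridge and one alkoxy group to give A6.
- In favour: the regiochemistry is polarity-matched, two ring bonds and the methyl are installed in one metal-free operation, and pyrones of the type of A7 are reachable by condensation chemistry.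
- Against: the substituted carbon of A8 must attack the most hindered carbon of A7, A8 is moisture-sensitive, and A7 again requires the complete branched chain as an acyl unit. A6 then needs removal of two aryl methyl ethers and a hindered ester from a decarboxylation-prone acid.
- Comparison: on mechanism the two plans are equal in resting on electronic polarisation for regiocontrol. On structure this alternative is better in that the carboxyl position is fixed from the start. On step economy and protecting-group economy it is worse, because the chosen plan ends on an unprotected precursor and needs no deprotection after the carboxyl is in place.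

Key step: step 6

Assumption: the target has no stereocentre, so its constitution is the full structure; 1, 2, 4 and magnesium methyl carbonate (2 M in DMF) are taken as stock chemicals.

## Route

Step 1
Reactants: 1 1,11-dibromoundecane; 2 isopropylmagnesium chloride
Product: 3 1-bromo-12-methyltridecane
Conditions: 1 (3 equiv), 2 (1 equiv, slow addition), Li2CuCl4 (3 mol %), NMP (4 equiv), THF, 0 °C → rt
Reagents that add atoms: none
Why: Copper-catalysed Kumada-type alkyl–alkyl coupling of a secondary Grignard reagent with a primary bromide is fast under Li2CuCl4/NMP; the threefold excess of 1 biases the outcome towards monosubstitution, and unchanged 1 is recovered by distillation or chromatography.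

Step 2
Reactants: 3 1-bromo-12-methyltridecane; 4 1-(bromomethyl)-3,5-dimethoxybenzene
Product: 6 1,3-dimethoxy-5-(13-methyltetradecyl)benzene, via 12-methyltridecylmagnesium bromide 5 (not isolated)
Conditions: Mg, THF, 50 °C; then slow addition to 4, Li2CuCl4 (3 mol %), THF, −30 → 0 °C
Reagents that add atoms: none
Why: Grignard formation from the primary bromide followed by copper-catalysed sp3–sp3 cross-coupling; the benzylic bromide is a highly reactive electrophile towards the organocopper intermediate, the methoxy groups are inert, and slow addition at low temperature limits halogen–magnesium exchange.

Step 3
Reactants: 6 1,3-dimethoxy-5-(13-methyltetradecyl)benzene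
Product: 8 2,4-dimethoxy-6-(13-methyltetradecyl)benzaldehyde, via aryl iminium chloride 7 (not isolated)
Conditions: POCl3 (2 equiv), DMF, 0 → 80 °C; then ice–H2O
Reagents that add atoms: N,N-dimethylformamide, CN(C)C=O; water, O
Why: Vilsmeier–Haack formylation; the chloroiminium electrophile attacks one of the two symmetry-equivalent carbons that are para to one methoxy group and ortho to the other, in preference to the more hindered carbon between the two methoxy groups, and the iminium substituent deactivates the ring against a second substitution before hydrolysis releases the aldehyde.

Step 4
Reactants: 8 2,4-dimethoxy-6-(13-methyltetradecyl)benzaldehyde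
Product: 10 1,5-dimethoxy-2-methyl-3-(13-methyltetradecyl)benzene, via benzylic alcohol 9 (not isolated)
Conditions: H2 (3 bar), 10% Pd/C, AcOH, cat. H2SO4, rt
Reagents that add atoms: none
Why: Catalytic hydrogenation of the aldehyde to 9 followed by acid-assisted benzylic hydrogenolysis; the ortho and para methoxy groups make the benzylic C–O bond easy to ionise and cleave on palladium, while the arene, the aryl ethers and the saturated chain are untouched at room temperature.

Step 5
Reactants: 10 1,5-dimethoxy-2-methyl-3-(13-methyltetradecyl)benzene
Product: 12 4-methyl-5-(13-methyltetradecyl)benzene-1,3-diol, via bis(dibromoboryl) aryl ether 11 (not isolated)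
Conditions: BBr3 (3 equiv), CH2Cl2, −78 °C → rt; then ice–H2O
Reagents that add atoms: none
Why: Lewis-acid cleavage of aryl methyl ethers; boron coordinates each ether oxygen, bromide attacks the methyl carbon in an SN2 step, and hydrolysis of 11 liberates the diol; no other group in 10 responds to BBr3.

Step 6
Reactants: 12 4-methyl-5-(13-methyltetradecyl)benzene-1,3-diol
Product: 14 2,4-dihydroxy-5-methyl-6-(13-methyltetradecyl)benzoic acid, via magnesium salicylate chelate 13 (not isolated)
Conditions: CH3OMgOCO2CH3 (2 M in DMF, 10 equiv), 120 °C, N2 sweep; then ice-cold 1 M HCl, extraction below 10 °C
Reagents that add atoms: magnesium methyl carbonate (methoxymagnesium methyl carbonate), COC(=O)O[Mg]OC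
Why: The diol exchanges with the reagent to give an aryloxymagnesium methyl carbonate and methanol, which the nitrogen stream removes. The magnesium-bound carbonate carbon is then delivered through a six-membered transition state to the ortho ring carbon, and loss of the ring proton restores aromaticity. This is an electrophilic aromatic substitution of Kolbe–Schmitt type, and its closest known counterpart is the carboxylation of 5-alkylresorcinols to 6-alkyl-2,4-dihydroxybenzoic acids with the same reagent. The salicylate is trapped as the six-membered magnesium chelate 13, which takes it out of the reversible carboxylation equilibrium, and cold aqueous HCl then frees 14. The product contains no new ring (the chelate ring is transient) and no stereocentre. The selectivity required is attack at the ring CH between a hydroxyl-bearing carbon and the chain, not at the CH between the two hydroxyls. In 12 the former is the only free carbon both ortho to one oxygen and para to the other, because its symmetry partner already carries the methyl from steps 3 and 4, so para-phenoxide donation makes it the most nucleophilic position. O-carboxylation is reversible and unproductive, and the alkyl groups are inert.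

## Compound list

1 | 1,11-dibromoundecane | BrCCCCCCCCCCCBr | starting material
2 | isopropylmagnesium chloride | CC(C)[Mg]Cl | starting material
3 | 1-bromo-12-methyltridecane | CC(C)CCCCCCCCCCCBr | intermediate
4 | 1-(bromomethyl)-3,5-dimethoxybenzene (3,5-dimethoxybenzyl bromide) | COc1cc(CBr)cc(OC)c1 | starting material
5 | 12-methyltridecylmagnesium bromide | CC(C)CCCCCCCCCCC[Mg]Br | intermediate (not isolated)
6 | 1,3-dimethoxy-5-(13-methyltetradecyl)benzene | COc1cc(OC)cc(CCCCCCCCCCCCC(C)C)c1 | intermediate
7 | N-{[2,4-dimethoxy-6-(13-methyltetradecyl)phenyl]methylidene}-N-methylmethanaminium chloride | COc1cc(OC)c(C=[N+](C)C)c(CCCCCCCCCCCCC(C)C)c1.[Cl-] | intermediate (not isolated)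
8 | 2,4-dimethoxy-6-(13-methyltetradecyl)benzaldehyde | COc1cc(OC)c(C=O)c(CCCCCCCCCCCCC(C)C)c1 | intermediate
9 | [2,4-dimethoxy-6-(13-methyltetradecyl)phenyl]methanol | COc1cc(OC)c(CO)c(CCCCCCCCCCCCC(C)C)c1 | intermediate (not isolated)
10 | 1,5-dimethoxy-2-methyl-3-(13-methyltetradecyl)benzene | COc1cc(OC)c(C)c(CCCCCCCCCCCCC(C)C)c1 | intermediate
11 | 1,3-bis(dibromoboryloxy)-4-methyl-5-(13-methyltetradecyl)benzene | Cc1c(OB(Br)Br)cc(OB(Br)Br)cc1CCCCCCCCCCCCC(C)C | intermediate (not isolated)
12 | 4-methyl-5-(13-methyltetradecyl)benzene-1,3-diol | Cc1c(O)cc(O)cc1CCCCCCCCCCCCC(C)C | intermediate
13 | magnesium 2-carboxylato-5-hydroxy-4-methyl-3-(13-methyltetradecyl)phenolate (six-membered O–Mg–O chelate) | Cc1c(O)cc2O[Mg]OC(=O)c2c1CCCCCCCCCCCCC(C)C | intermediate (not isolated)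
14 | 2,4-dihydroxy-5-methyl-6-(13-methyltetradecyl)benzoic acid | Cc1c(O)cc(O)c(C(=O)O)c1CCCCCCCCCCCCC(C)C | target

## Step count and least certain steps

Total step count: 6. Longest linear sequence: 6 (steps 1 to 6; 4 enters as a stock compound in step 2).

Step 6 (key step). Two processes are the most likely to go wrong. The first is competing carboxylation at the carbon between the two hydroxyls, or stalled conversion because the reacting carbon is shielded by the chain, which is itself buttressed by the neighbouring methyl. The second is loss of CO2 from the product during acidic work-up or purification. The fallback sets out from 12 and returns at 14. Vilsmeier–Haack formylation of 12 (POCl3, DMF, then aqueous hydrolysis) at the same ortho/para carbon should give 2,4-dihydroxy-5-methyl-6-(13-methyltetradecyl)benzaldehyde F1. Chlorite oxidation of F1 (NaClO2, NaH2PO4, DMSO–H2O, with DMSO as hypochlorite scavenger) should then give 14. The formylation is irreversible and kinetically governed by para activation, and the oxidation is mild and near neutral, so neither regiochemical equilibration nor thermal decarboxylation is invited.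

Step 1. The most likely failure is double substitution of the dibromide, together with incomplete separation of 3 from the excess of 1; residual 1 would form a bis-Grignard reagent in step 2. The fallback sets out from 2 and returns at 3. 11-Bromoundecan-1-ol F2 is treated with 2 (2.2 equiv, the first equivalent forming the alkoxide) and Li2CuCl4 in THF to give 12-methyltridecan-1-ol F3, which has only one reactive carbon–bromine bond to offer and is easily purified as an alcohol. An Appel reaction on F3 (CBr4, PPh3, CH2Cl2) then gives 3.

Step 2. The most likely failure is homocoupling of the benzylic bromide through halogen–magnesium exchange, or its reduction, at the expense of cross-coupling. The fallback sets out from 3 and returns at 6. Heating 3 with PPh3 in MeCN gives (12-methyltridecyl)triphenylphosphonium bromide F4. Deprotonation of F4 with NaHMDS in THF and Wittig reaction with 3,5-dimethoxybenzaldehyde F5 gives 1,3-dimethoxy-5-(13-methyltetradec-1-en-1-yl)benzene F6 as an E/Z mixture of no consequence. Hydrogenation of F6 (H2, Pd/C, EtOAc) gives 6. This costs two extra steps but uses only routine transformations.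

Step 3. The most likely failure is partial formylation at the carbon between the two methoxy groups, which would call for separation of regioisomers. The fallback sets out from 6 and returns at 10, bypassing 8. Bromination of 6 with NBS in MeCN at 0 °C, which is strongly para-directed, should give 2-bromo-1,5-dimethoxy-3-(13-methyltetradecyl)benzene F7. Bromine–lithium exchange on F7 (n-BuLi, THF, −78 °C) and quenching with MeI installs the methyl directly and gives 10.

## Further compounds

F1 | step 6 | 2,4-dihydroxy-5-methyl-6-(13-methyltetradecyl)benzaldehyde | Cc1c(O)cc(O)c(C=O)c1CCCCCCCCCCCCC(C)C
F2 | step 1 | 11-bromoundecan-1-ol | OCCCCCCCCCCCBr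
F3 | step 1 | 12-methyltridecan-1-ol | CC(C)CCCCCCCCCCCO
F4 | step 2 | (12-methyltridecyl)triphenylphosphonium bromide | CC(C)CCCCCCCCCCC[P+](c1ccccc1)(c1ccccc1)c1ccccc1.[Br-]
F5 | step 2 | 3,5-dimethoxybenzaldehyde | COc1cc(C=O)cc(OC)c1
F6 | step 2 | 1,3-dimethoxy-5-(13-methyltetradec-1-en-1-yl)benzene (E/Z mixture, geometry not defined) | COc1cc(OC)cc(C=CCCCCCCCCCCC(C)C)c1
F7 | step 3 | 2-bromo-1,5-dimethoxy-3-(13-methyltetradecyl)benzene | COc1cc(OC)c(Br)c(CCCCCCCCCCCCC(C)C)c1
A1 | alternative 1 | 7-hydroxy-2,2,6-trimethyl-5-(13-methyltetradecyl)-4H-1,3-benzodioxin-4-one | CC1(C)OC(=O)c2c(O1)cc(O)c(C)c2CCCCCCCCCCCCC(C)C
A2 | alternative 1 | 2,2-dimethyl-6-(3,17-dimethyl-2,4-dioxooctadecyl)-4H-1,3-dioxin-4-one (racemic at the enolisable methine) | CC1(C)OC(=O)C=C(CC(=O)C(C)C(=O)CCCCCCCCCCCCC(C)C)O1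
A3 | alternative 2 | methyl 4-acetoxy-2-hydroxy-5-methyl-6-(13-methyltetradecyl)benzoate | COC(=O)c1c(O)cc(OC(C)=O)c(C)c1CCCCCCCCCCCCC(C)C
A4 | alternative 2 | methyl 4-acetoxy-4-methyl-3-(13-methyltetradecyl)hex-2-en-5-ynoate (alkene geometry and quaternary centre not defined; both are erased in the arene) | COC(=O)C=C(CCCCCCCCCCCCC(C)C)C(C)(OC(C)=O)C#C
A5 | alternative 2 | carbon monoxide | [C-]#[O+]
A6 | alternative 3 | methyl 2,4-dimethoxy-5-methyl-6-(13-methyltetradecyl)benzoate | COC(=O)c1c(OC)cc(OC)c(C)c1CCCCCCCCCCCCC(C)C
A7 | alternative 3 | methyl 4-methoxy-6-(13-methyltetradecyl)-2-oxo-2H-pyran-5-carboxylate | COC(=O)C1=C(CCCCCCCCCCCCC(C)C)OC(=O)C=C1OC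
A8 | alternative 3 | 1,1-dimethoxyprop-1-ene | CC=C(OC)OC
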